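**Retrosynthetic overview**

- Feature: C4 of ring C is bonded to C4a, which lies between the two oxygen-bearing ring-A carbons C5 and C8a. A nitrile oxide placed on C4 therefore carries two ortho oxygen substituents and is persistent, and the C4(=O)–C3–C2(–O1) unit of ring C can be stored as an isoxazole (N on C4, O on C2).
- Disconnections, backwards: five O–CH3 bonds; O1–C2 (acid closure, O8a being the only free phenol); the isoxazole N–O bond; C3–C4 and O–C2 ([3+2] of a ring-A nitrile oxide with the ring-B arylacetylene); C4–C4a (ortho-formylation); the CH2–aryl bond of the C8 benzyl group (Grignard addition to a salicylaldehyde, then deoxygenation).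
- Ring order: rings A, B and the benzyl ring are bought; the isoxazole ring is formed in step 6 and opened in step 7; ring C (pyranone) is closed in step 8.

Key step: step 6

Remark on the chemistry: 1, 2 and 11 are taken as purchased; the oxime is drawn E, and its geometry is of no consequence because the nitrile oxide is linear.

**Route**

Step 1
Reactants: 1 4-bromoanisole; 2 2-hydroxy-4,6-dimethoxybenzaldehyde
Product: 4 2-[hydroxy(4-methoxyphenyl)methyl]-3,5-dimethoxyphenol (racemic), via arylmagnesium bromide 3 (not isolated)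
Conditions: 1, Mg, THF, reflux; then 2 (0.4 equiv), THF, 0 °C to rt; aq. NH4Cl
Reagents that add atoms: none
Why: Grignard addition to an aldehyde: one equivalent of 3 is spent on the phenol proton and a further equivalent adds to the formyl group of the resulting magnesium phenoxide (hence the excess), giving a racemic carbinol whose stereocentre is removed in step 2.

Step 2
Reactants: 4 2-[hydroxy(4-methoxyphenyl)methyl]-3,5-dimethoxyphenol
Product: 6 2-(4-methoxybenzyl)-3,5-dimethoxyphenol, via ortho-quinone methide 5 (not isolated)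
Conditions: Et3SiH (3 equiv), TFA (3 equiv), CH2Cl2, −20 to 0 °C, slow addition of 4
Reagents that add atoms: none
Why: Ionic hydrogenation (Kursanov–Parnes type): acid ionises the doubly benzylic ortho-hydroxy carbinol to ortho-quinone methide 5 (in TFA its O-protonated form, a benzhydryl cation stabilised by both electron-rich rings), which takes hydride from the silane, while excess silane, slow addition of 4 and low temperature should keep the cation from alkylating a second arene and the product from losing its benzyl group.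

Step 3
Reactants: 6 2-(4-methoxybenzyl)-3,5-dimethoxyphenol
Product: 8 2-hydroxy-4,6-dimethoxy-3-(4-methoxybenzyl)benzaldehyde, via hydroxymethylphenol 7 (not isolated)
Conditions: MgCl2, Et3N, (CH2O)n, MeCN, reflux; cold 1 M HCl work-up
Reagents that add atoms: paraformaldehyde (as formaldehyde), C=O
Why: Magnesium-mediated ortho-formylation (Casnati–Skattebøl): formaldehyde bound to the magnesium phenoxide is delivered to the only free ortho carbon (C6 of 6, between OH and OMe) to give hydroxymethylphenol 7, which a second formaldehyde oxidises by hydride transfer, so that the carbon that becomes C4 sits next to the oxygen that becomes O1 and the ring carbon between the two methoxy groups, which is not ortho to the phenoxide, is left alone.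

Step 4
Reactants: 8 2-hydroxy-4,6-dimethoxy-3-(4-methoxybenzyl)benzaldehyde
Product: 9 4,6-dimethoxy-3-(4-methoxybenzyl)-2-(methoxymethoxy)benzaldehyde
Conditions: NaH, MOMCl, DMF, 0 °C to rt
Reagents that add atoms: chloromethyl methyl ether (MOMCl), COCCl
Why: Williamson-type O-alkylation of the sodium phenoxide (full deprotonation is needed for this chelated, doubly flanked phenol), installing an acetal that masks the future O1 during oxidation and cycloaddition and can later be removed by acid that leaves the methyl ethers in place.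

Step 5
Reactants: 9 4,6-dimethoxy-3-(4-methoxybenzyl)-2-(methoxymethoxy)benzaldehyde
Product: 10 (E)-4,6-dimethoxy-3-(4-methoxybenzyl)-2-(methoxymethoxy)benzaldehyde oxime
Conditions: NH2OH·HCl, NaOAc, EtOH/H2O, rt
Reagents that add atoms: hydroxylamine hydrochloride, Cl.NO
Why: Oxime condensation under acetate buffer, mild enough for the acetal, expected to give the E aldoxime, whose geometry is in any case lost in the linear nitrile oxide.

Step 6
Reactants: 10 (E)-4,6-dimethoxy-3-(4-methoxybenzyl)-2-(methoxymethoxy)benzaldehyde oxime; 11 4-ethynyl-1,2-dimethoxybenzene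
Product: 13 5-(3,4-dimethoxyphenyl)-3-[4,6-dimethoxy-3-(4-methoxybenzyl)-2-(methoxymethoxy)phenyl]isoxazole, via nitrile oxide 12 (not isolated)
Conditions: PhI(OAc)2 (1.2 equiv), 11 (2 equiv), MeOH/CH2Cl2, 0 °C, then 40 °C
Reagents that add atoms: none
Why: PhI(OAc)2, a trivalent iodine oxidant, dehydrogenates the aldoxime to nitrile oxide 12 (ligand exchange at iodine, then loss of iodobenzene and acetic acid), and 12 adds to the terminal alkyne 11 in a concerted, thermally allowed [3+2] (Huisgen) cycloaddition that joins the nitrile oxide carbon (future C4) to the terminal alkyne carbon (future C3) and the dipole oxygen to the aryl-bearing alkyne carbon (future C2). The closest known reaction type is the cycloaddition of 2,6-disubstituted benzonitrile oxides with arylacetylenes to 3,5-diarylisoxazoles. The isoxazole ring is closed by this intermolecular cycloaddition, both of its new bonds being made in one step, and no stereocentre is formed. Two selectivities are needed: cycloaddition must outrun dimerisation of the dipole, and the dipole oxygen must end on the aryl-bearing carbon (3,5- and not 3,4-diaryl) so that ring B sits on C2. The first is secured by the OMOM and OMe groups on both ortho positions (the C8a and C5 oxygens), which block furoxan formation so that 12 survives the gentle warming that this electron-rich pair needs, and the second by the steric and frontier-orbital bias of a terminal arylacetylene, which places the hindered nitrile oxide carbon on the unsubstituted alkyne carbon. The iodine oxidant is preferred to N-chlorosuccinimide or hypochlorite because these would halogenate the free ring-A carbon between the two methoxy groups.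

Step 7
Reactants: 13 5-(3,4-dimethoxyphenyl)-3-[4,6-dimethoxy-3-(4-methoxybenzyl)-2-(methoxymethoxy)phenyl]isoxazole
Product: 14 (Z)-3-amino-1-(3,4-dimethoxyphenyl)-3-[4,6-dimethoxy-3-(4-methoxybenzyl)-2-(methoxymethoxy)phenyl]prop-2-en-1-one
Conditions: Mo(CO)6 (1 equiv), MeCN/H2O, reflux
Reagents that add atoms: none
Why: Reductive N–O cleavage of an isoxazole by zerovalent molybdenum with water as proton source, a known unmasking of isoxazoles to β-amino enones, run under neutral conditions that spare the acetal and give the Z isomer held by an N–H···O=C hydrogen bond.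

Step 8
Reactants: 14 (Z)-3-amino-1-(3,4-dimethoxyphenyl)-3-[4,6-dimethoxy-3-(4-methoxybenzyl)-2-(methoxymethoxy)phenyl]prop-2-en-1-one
Product: 17 2-(3,4-dimethoxyphenyl)-5,7-dimethoxy-8-(4-methoxybenzyl)-4H-chromen-4-one, via free-phenol enaminone 15 (not isolated), via 1,3-diketone 16 (not isolated)
Conditions: 3 M aq. HCl/EtOH, reflux
Reagents that add atoms: water, O
Why: Aqueous acid removes the methoxymethyl acetal (giving 15), hydrolyses the vinylogous amide to 1,3-diketone 16 (the C4 carbonyl oxygen coming from water) and cyclodehydrates it as in the closing stage of a Baker–Venkataraman flavone synthesis, the O1–C2 bond being formed by the only free phenol next to the side chain (the C5 oxygen is still a methyl ether), so that only the 8-benzyl isomer can arise.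

Step 9
Reactants: 17 2-(3,4-dimethoxyphenyl)-5,7-dimethoxy-8-(4-methoxybenzyl)-4H-chromen-4-one
Product: 18 8-(4-hydroxybenzyl)luteolin, 2-(3,4-dihydroxyphenyl)-5,7-dihydroxy-8-(4-hydroxybenzyl)-4H-chromen-4-one
Conditions: BBr3 (12 equiv), CH2Cl2, −78 °C to rt; MeOH at −78 °C, then aq. NaHCO3
Reagents that add atoms: none
Why: Lewis-acid cleavage of aryl methyl ethers (bromide attack on the methyl group of each boron-complexed ether), a known way to demethylate polymethoxyflavones, run under anhydrous conditions in which the pyranone ring cannot open, so that no Wessely–Moser interchange of O1 and the C5 oxygen is expected, with a cold buffered quench to keep the contact of the product with HBr short.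

**Compound list**

1 | 4-bromoanisole | COc1ccc(Br)cc1 | starting material
2 | 2-hydroxy-4,6-dimethoxybenzaldehyde | COc1cc(O)c(C=O)c(OC)c1 | starting material
3 | 4-methoxyphenylmagnesium bromide | COc1ccc([Mg]Br)cc1 | intermediate (not isolated)
4 | 2-[hydroxy(4-methoxyphenyl)methyl]-3,5-dimethoxyphenol (racemic) | COc1ccc(C(O)c2c(O)cc(OC)cc2OC)cc1 | intermediate
5 | 6-(4-methoxybenzylidene)-3,5-dimethoxycyclohexa-2,4-dien-1-one (ortho-quinone methide; transient, exocyclic alkene geometry not fixed) | COc1ccc(C=C2C(=O)C=C(OC)C=C2OC)cc1 | intermediate (not isolated)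
6 | 2-(4-methoxybenzyl)-3,5-dimethoxyphenol | COc1ccc(Cc2c(O)cc(OC)cc2OC)cc1 | intermediate
7 | 2-(hydroxymethyl)-3,5-dimethoxy-6-(4-methoxybenzyl)phenol | COc1ccc(Cc2c(O)c(CO)c(OC)cc2OC)cc1 | intermediate (not isolated)
8 | 2-hydroxy-4,6-dimethoxy-3-(4-methoxybenzyl)benzaldehyde | COc1ccc(Cc2c(O)c(C=O)c(OC)cc2OC)cc1 | intermediate
9 | 4,6-dimethoxy-3-(4-methoxybenzyl)-2-(methoxymethoxy)benzaldehyde | COCOc1c(Cc2ccc(OC)cc2)c(OC)cc(OC)c1C=O | intermediate
10 | (E)-4,6-dimethoxy-3-(4-methoxybenzyl)-2-(methoxymethoxy)benzaldehyde oxime | COCOc1c(Cc2ccc(OC)cc2)c(OC)cc(OC)c1/C=N/O | intermediate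
11 | 4-ethynyl-1,2-dimethoxybenzene | C#Cc1ccc(OC)c(OC)c1 | starting material
12 | 4,6-dimethoxy-3-(4-methoxybenzyl)-2-(methoxymethoxy)benzonitrile oxide | COCOc1c(Cc2ccc(OC)cc2)c(OC)cc(OC)c1C#[N+][O-] | intermediate (not isolated)
13 | 5-(3,4-dimethoxyphenyl)-3-[4,6-dimethoxy-3-(4-methoxybenzyl)-2-(methoxymethoxy)phenyl]isoxazole | COCOc1c(Cc2ccc(OC)cc2)c(OC)cc(OC)c1-c1cc(-c2ccc(OC)c(OC)c2)on1 | intermediate
14 | (Z)-3-amino-1-(3,4-dimethoxyphenyl)-3-[4,6-dimethoxy-3-(4-methoxybenzyl)-2-(methoxymethoxy)phenyl]prop-2-en-1-one | COCOc1c(Cc2ccc(OC)cc2)c(OC)cc(OC)c1/C(N)=C/C(=O)c1ccc(OC)c(OC)c1 | intermediate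
15 | (Z)-3-amino-1-(3,4-dimethoxyphenyl)-3-[2-hydroxy-4,6-dimethoxy-3-(4-methoxybenzyl)phenyl]prop-2-en-1-one | Oc1c(Cc2ccc(OC)cc2)c(OC)cc(OC)c1/C(N)=C/C(=O)c1ccc(OC)c(OC)c1 | intermediate (not isolated)
16 | 1-(3,4-dimethoxyphenyl)-3-[2-hydroxy-4,6-dimethoxy-3-(4-methoxybenzyl)phenyl]propane-1,3-dione | Oc1c(Cc2ccc(OC)cc2)c(OC)cc(OC)c1C(=O)CC(=O)c1ccc(OC)c(OC)c1 | intermediate (not isolated)
17 | 2-(3,4-dimethoxyphenyl)-5,7-dimethoxy-8-(4-methoxybenzyl)-4H-chromen-4-one | O=c1cc(-c2ccc(OC)c(OC)c2)oc2c(Cc3ccc(OC)cc3)c(OC)cc(OC)c12 | intermediate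
18 | 8-(4-hydroxybenzyl)luteolin, 2-(3,4-dihydroxyphenyl)-5,7-dihydroxy-8-(4-hydroxybenzyl)-4H-chromen-4-one | O=c1cc(-c2ccc(O)c(O)c2)oc2c(Cc3ccc(O)cc3)c(O)cc(O)c12 | target

**Step count and risks**

Total steps: 9. Longest linear sequence: 9 steps (2 to 18; 1 enters in step 1 and 11 in step 6).

Steps most likely to fail:

1. Step 6. The oxidant may attack the electron-rich rings or the benzylic CH2 in competition with oxidation of the oxime. Alternatively, the hindered, electron-rich dipole may add so slowly to the electron-rich alkyne that isomerisation to the isocyanate and slow dimerisation take over. The fallback sets out from 9 and 11 and comes back at 17, bypassing steps 5 to 8. Deprotonation of 11 with n-BuLi (THF, −78 °C) gives lithium (3,4-dimethoxyphenyl)acetylide F1. It is added to aldehyde 9 to give racemic 1-[4,6-dimethoxy-3-(4-methoxybenzyl)-2-(methoxymethoxy)phenyl]-3-(3,4-dimethoxyphenyl)prop-2-yn-1-ol F2. MnO2 in CH2Cl2 should oxidise this to 1-[4,6-dimethoxy-3-(4-methoxybenzyl)-2-(methoxymethoxy)phenyl]-3-(3,4-dimethoxyphenyl)prop-2-yn-1-one F3. Conjugate addition of Et2NH (EtOH, rt) should give (E)-3-(diethylamino)-3-(3,4-dimethoxyphenyl)-1-[4,6-dimethoxy-3-(4-methoxybenzyl)-2-(methoxymethoxy)phenyl]prop-2-en-1-one F4. Aqueous HCl/EtOH at reflux then removes the acetal to give (E)-3-(diethylamino)-3-(3,4-dimethoxyphenyl)-1-[2-hydroxy-4,6-dimethoxy-3-(4-methoxybenzyl)phenyl]prop-2-en-1-one F5, whose phenol displaces diethylamine at C2 by addition–elimination (six-membered closure, no aurone) to give 17. In this variant C4 and its oxygen come from the aldehyde of 9 and C3–C2 from the alkyne.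

2. Step 9. Ether cleavage may stop early because partly demethylated boron chelates precipitate. Once the C5 hydroxyl is free and HBr is present at the quench, acid may also open and re-close the pyranone through the C5 oxygen (Wessely–Moser interchange, moving the benzyl group from C8 to C6) or strip the benzyl group by ipso-protonation of ring A. The fallback sets out from 17 and comes back at 18. BCl3 (CH2Cl2, 0 °C) should cleave only the chelated 5-methyl ether to give 2-(3,4-dimethoxyphenyl)-5-hydroxy-7-methoxy-8-(4-methoxybenzyl)-4H-chromen-4-one F6. MsCl, Et3N and DMAP (CH2Cl2) convert the 5-hydroxyl into 2-(3,4-dimethoxyphenyl)-7-methoxy-8-(4-methoxybenzyl)-4-oxo-4H-chromen-5-yl methanesulfonate F7. The sulfonate survives BBr3, keeps the C5 oxygen blocked so that it cannot change places with O1, and makes ring A less prone to protonation. BBr3 (CH2Cl2, −78 °C to rt) then cleaves the four remaining methyl ethers to give 2-(3,4-dihydroxyphenyl)-7-hydroxy-8-(4-hydroxybenzyl)-4-oxo-4H-chromen-5-yl methanesulfonate F8. NaOH in aqueous MeOH at rt under argon removes the sulfonate, and cold acidification gives 18.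

3. Step 2. The benzhydryl cation may be intercepted by the electron-rich rings of a second molecule (Friedel–Crafts self-condensation) faster than hydride is transferred, and acid may remove the 4-methoxybenzyl group from 6 by ipso-protonation. The fallback sets out from 2, uses Grignard reagent 3 and comes back at 6, replacing steps 1 and 2. Boc2O, DMAP (cat.) and i-Pr2NEt in THF convert 2 into tert-butyl (2-formyl-3,5-dimethoxyphenyl) carbonate F9. Addition of 3 (1.05 equiv, THF, −78 °C) gives, as its magnesium alkoxide, racemic tert-butyl 2-[hydroxy(4-methoxyphenyl)methyl]-3,5-dimethoxyphenyl carbonate F10. The Boc group shifts to the benzylic oxygen and the phenoxide expels tert-butyl carbonate, which forms ortho-quinone methide 5 under basic conditions. NaBH4, added before warming, reduces 5 in the same flask to 6, so that neither acid nor a free cation is involved.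

**Further compounds**

F1 | step 6 | lithium (3,4-dimethoxyphenyl)acetylide | [Li]C#Cc1ccc(OC)c(OC)c1
F2 | step 6 | 1-[4,6-dimethoxy-3-(4-methoxybenzyl)-2-(methoxymethoxy)phenyl]-3-(3,4-dimethoxyphenyl)prop-2-yn-1-ol (racemic) | COCOc1c(Cc2ccc(OC)cc2)c(OC)cc(OC)c1C(O)C#Cc1ccc(OC)c(OC)c1
F3 | step 6 | 1-[4,6-dimethoxy-3-(4-methoxybenzyl)-2-(methoxymethoxy)phenyl]-3-(3,4-dimethoxyphenyl)prop-2-yn-1-one | COCOc1c(Cc2ccc(OC)cc2)c(OC)cc(OC)c1C(=O)C#Cc1ccc(OC)c(OC)c1
F4 | step 6 | (E)-3-(diethylamino)-3-(3,4-dimethoxyphenyl)-1-[4,6-dimethoxy-3-(4-methoxybenzyl)-2-(methoxymethoxy)phenyl]prop-2-en-1-one | COCOc1c(Cc2ccc(OC)cc2)c(OC)cc(OC)c1C(=O)/C=C(/N(CC)CC)c1ccc(OC)c(OC)c1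
F5 | step 6 | (E)-3-(diethylamino)-3-(3,4-dimethoxyphenyl)-1-[2-hydroxy-4,6-dimethoxy-3-(4-methoxybenzyl)phenyl]prop-2-en-1-one | Oc1c(Cc2ccc(OC)cc2)c(OC)cc(OC)c1C(=O)/C=C(/N(CC)CC)c1ccc(OC)c(OC)c1
F6 | step 9 | 2-(3,4-dimethoxyphenyl)-5-hydroxy-7-methoxy-8-(4-methoxybenzyl)-4H-chromen-4-one | O=c1cc(-c2ccc(OC)c(OC)c2)oc2c(Cc3ccc(OC)cc3)c(OC)cc(O)c12
F7 | step 9 | 2-(3,4-dimethoxyphenyl)-7-methoxy-8-(4-methoxybenzyl)-4-oxo-4H-chromen-5-yl methanesulfonate | O=c1cc(-c2ccc(OC)c(OC)c2)oc2c(Cc3ccc(OC)cc3)c(OC)cc(OS(C)(=O)=O)c12
F8 | step 9 | 2-(3,4-dihydroxyphenyl)-7-hydroxy-8-(4-hydroxybenzyl)-4-oxo-4H-chromen-5-yl methanesulfonate | O=c1cc(-c2ccc(O)c(O)c2)oc2c(Cc3ccc(O)cc3)c(O)cc(OS(C)(=O)=O)c12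
F9 | step 2 | tert-butyl (2-formyl-3,5-dimethoxyphenyl) carbonate | COc1cc(OC)c(C=O)c(OC(=O)OC(C)(C)C)c1
F10 | step 2 | tert-butyl 2-[hydroxy(4-methoxyphenyl)methyl]-3,5-dimethoxyphenyl carbonate (racemic) | COc1ccc(C(O)c2c(OC)cc(OC)cc2OC(=O)OC(C)(C)C)cc1
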